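## Structural features

The target is a tetramer of C6C3 units: guaiacyl ring A, two syringyl rings B and C, and ring D, which carries the (E)-propenal. A–B and B–C are joined as arylglycerol 8-O-4′ ethers (C7(OH)–C8(O-aryl)–C9H2OH), and C–D as an 8-5′ unit closed to a trans-2-aryl-3-hydroxymethyl-2,3-dihydrobenzofuran (O1–C7″ and C8″–C3a of ring D). The six stereocentres form three adjacent pairs, C7/C8 (R,S, erythro), C7′/C8′ (R,S, erythro) and C7″/C8″ (C2/C3 of the furan, R,S, trans), and each pair is insulated from the next by a benzene ring, so no pair can steer another. The same triad therefore occurs three times: an oxygen-bearing benzylic C7 next to a C8 that carries a CH2OH group and a third substituent X, with X = O–C4 of ring B, O–C4 of ring C, or C3a of ring D. Both ether oxygens sit between two ortho methoxy groups and on a doubly branched secondary carbon, which makes SN2 at C8 or C8′ the weak point of classical routes. Fragile functions are the benzylic alcohols para to oxygen (ionisation and epimerisation in acid; retro-aldol or β-ether cleavage in base whenever C9 is a carbonyl), the free phenol of ring A, and the enal, which tolerates neither alkene-cleaving oxidants nor hydride. The real difficulty is absolute and relative control in three remote pairs together with the two hindered ethers, solved convergently. The key step exploits C8′: read with its CH2OH as a masked vinyl group, C8′(O–ring C)(CH=CH2) is the γ-carbon of an (E)-γ-aryloxyallylboron reagent grown on the phenol oxygen of ring C, and the C7′–C8′ bond is its addition to the aldehyde carbon on ring B.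

## Logic of the disconnections

35 ⇒ 34. The three O–Si bonds (phenol of ring A, O7, O9″) are cut last. The silyl groups exist because the phenol and C7–OH would quench the organolithium of step 6 and compete for boron. The demand is a fluoride source that spares the enal.

34 ⇒ 31 + 32. The C5(ring D)–Cα bond of the enal is cut. The enal cannot coexist with alkene cleavage or borohydride, so ring D travels from 12 onward as an inert aryl bromide. The demand is a cross-coupling that tolerates three free hydroxyl groups and a mild acetal hydrolysis.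

31 ⇒ 29. Both C9 and C9′ hydroxymethyl groups are traced back to vinyl groups in one operation. The gain is that C8 and C8′ are never α to a carbonyl until the last moment. The demand is that the α-aryloxy dialdehyde 30 is reduced before it epimerises.

29 ⇒ 11 + 27 (through 28). This is the key cut: the C7′–C8′ bond with both of its stereocentres, in the middle of the molecule, dividing it into two halves of similar size. In one sentence: a chiral-acid-controlled anti-selective allylboration adds the γ-aryloxyallylboronate 28, grown on the phenol oxygen of the finished phenylcoumaran, to the aldehyde 11, while C9 and C9′ are still vinyl groups. The hindered C8′–O–aryl ether is already present in 27 as an ether made at a primary carbon. The demands are E geometry in 28, catalyst control over remote stereocentres, and that the transposition catalyst never meets the vinyl group of 11.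

27 ⇒ 26 ⇒ 25. The C–B bond comes from alkyne hydroboration and the O–Si bond from silylation. The propargyl group has served as the phenol protecting group of ring C since 20 and now becomes the C8′/C9′ donor.

25 ⇒ 23 ⇒ 22. C9″–OH is traced to a vinyl group, cleaved only after ring closure so that C2 anchors C3 at the aldehyde stage. The O1–C2 bond of the furan is then cut: ring closure by the ortho phenol onto the benzylic cation gives the trans ring, so C7″ need not be controlled in the open chain. The demand is that cation capture beats rearrangement.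

22 ⇒ 18 + 20 (through 21). The C7″–C8″ bond is cut by the same allylboration, now with an aryl carbon (C3a of ring D) as γ-substituent. Only C8″ has to be set here.

18 ⇒ 16 + 17; 16 ⇒ 15 ⇒ 14 ⇒ 12 + 13. The boron-bearing carbon comes from cross-metathesis. The C3a–C bond comes from an aromatic Claisen rearrangement, whose regiochemistry is fixed because one ortho position carries OMe. This gives the contiguous O/OMe/C pattern of ring D with Br para to oxygen.

20 ⇒ 19 + 4. The ether C–O bond is made at a primary propargylic carbon.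

11 ⇒ 9 ⇒ 8. The formyl carbon (future C7′) is attached at the C–Br bond of ring B. The O–Si bond masks the only acidic proton.

8 ⇒ 6 + 2 (through 7); 6 ⇒ 5 ⇒ 3 + 4; 2 ⇒ 1. The C7–C8 bond and its two stereocentres come from the same allylboration on small partners, which also tests the method. The ring-B ether oxygen is again attached at a primary carbon. Each transposition is run on a boronate that has no other terminal alkene, which dictates the order of assembly.

## Other disconnections considered

Alternative 1: (the first that comes to mind) Cut C7–C8 and C7′–C8′ as ester-level aldol bonds and grow the chain linearly outward from the phenol of a phenylcoumaran made by oxidative 8-5′ coupling. The forward key step is addition of the lithium enolate of aryloxyacetate A1, or of the boron enolate of its N-acyloxazolidinone A2 (using the auxiliary enantiomer that gives the target's configuration at C8′), to the next aryl aldehyde. The Z-enolate of A2 in a closed chair should give the syn (threo) aldol, the wrong relative configuration for both units. Correction would need SN2 inversion at an ionisable p-alkoxybenzylic carbon, twice. The enolate of A1 would favour erythro but offers no absolute control over pairs that are remote from each other. The ester oxidation level keeps C8–H α to a carbonyl through several steps and costs an auxiliary and a reduction per unit. The sequence is linear on the most valuable fragment, and the oxidative coupling gives a racemic phenylcoumaran.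

Alternative 2: Cut both C7–H/C7′–H bonds at once: a double dynamic kinetic transfer hydrogenation of the bis(α-aryloxy-β-keto ester) A3, whose C8 and C8′ are stereolabile. The forward key step is a Noyori-type transfer hydrogenation that would set four stereocentres in one operation. The idea is attractive, but an outer-sphere hydride transfer should follow the polar Felkin–Anh arrangement (C–OAr bond anti to the incoming hydride), which leads to the syn (threo) alcohols. The erythro target would then require a double inversion at C7 and C7′. The third pair is not addressed, and two ester reductions remain.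

Alternative 3: Cut the aryl–C7′ bond. The forward key step is addition of aryllithium 10 to the α-aryloxy aldehyde A4, whose C8′ would come from a glycerate by Mitsunobu etherification, with C7′ set by 1,2-induction (polar Felkin–Anh, erythro, the right sense). The transition state is open, and the selectivity depends on suppressing chelation by the aryl ether and its flanking OMe groups, which would give threo. A4 is an enolisable, configurationally labile aldehyde exposed to a basic aryllithium. The Mitsunobu step returns the substitution at a hindered secondary carbon that the plan was meant to avoid, and the aryl bromide of ring D would scramble with 10. The chosen plan fixes the relative configuration by alkene geometry in a closed chair and the absolute configuration by a catalyst.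

Key step: step 17

Remark 1: the facial sense of the phosphoric acid is taken from the accepted hydrogen-bond model, in which the (R)-acid delivers the allyl group to the Re face of an aryl aldehyde. Steps 4, 12 and 17 all need Si-face addition and are written with (S)-TRIP, (S)-3,3′-bis(2,4,6-triisopropylphenyl)-1,1′-binaphthyl-2,2′-diyl hydrogen phosphate. If the sense were reversed for γ-substituted boronates, the (R)-acid would be used in all three steps.

Remark 2: 3, 12, 17 and 32 are taken as commercial. In names, TBS = tert-butyldimethylsilyl, TIPS = triisopropylsilyl, MOM = methoxymethyl, Bpin = 4,4,5,5-tetramethyl-1,3,2-dioxaborolan-2-yl. Locants C7–C9, C7′–C9′ and C7″–C9″ are the side chains on rings A, B and C.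

## Steps

Step 1
Reactants: 1 vanillin (4-hydroxy-3-methoxybenzaldehyde)
Product: 2 3-methoxy-4-(TIPSO)benzaldehyde
Conditions: TIPSCl, imidazole, DMF, rt
Reagents that add atoms: chlorotri(propan-2-yl)silane (TIPSCl), CC(C)[Si](Cl)(C(C)C)C(C)C
Why: Standard silylation of a phenol; the bulky aryl silyl ether should survive the organolithium of step 6, borohydride and mild base, and it keeps the aldehyde electrophilic for step 4.

Step 2
Reactants: 3 4-bromo-2,6-dimethoxyphenol; 4 propargyl bromide (3-bromoprop-1-yne)
Product: 5 5-bromo-1,3-dimethoxy-2-(prop-2-yn-1-yloxy)benzene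
Conditions: K2CO3, DMF, rt
Reagents that add atoms: none
Why: Williamson etherification (SN2) at a primary propargylic carbon; this is how the crowded 2,6-dimethoxyphenyl ether oxygen of the A–B link is introduced, so no substitution at the secondary C8 is ever needed.

Step 3
Reactants: 5
Product: 6 2-[(E)-3-(4-bromo-2,6-dimethoxyphenoxy)prop-1-en-1-yl]-4,4,5,5-tetramethyl-1,3,2-dioxaborolane
Conditions: pinacolborane, Cp2Zr(H)Cl (10 mol%), Et3N (10 mol%), neat, 60 °C
Reagents that add atoms: pinacolborane, [H]B1OC(C)(C)C(C)(C)O1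
Why: Zirconium-hydride-catalysed hydroboration of a terminal alkyne is a syn, anti-Markovnikov addition and should give the (E)-alkenylboronate with boron on the terminal carbon; aryl bromide and ethers are inert.

Step 4
Reactants: 6; 2
Product: 8 (1R,2S)-2-(4-bromo-2,6-dimethoxyphenoxy)-1-[3-methoxy-4-(TIPSO)phenyl]but-3-en-1-ol, via allylboronate 7 (not isolated)
Conditions: [Ir(cod)(PPh2Me)2]PF6 (3 mol%, activated with H2, then Ar), THF, rt; Florisil pad, toluene; 2, (S)-TRIP (5 mol%), 4 Å MS, −30 °C; aq. NaHCO3
Reagents that add atoms: none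
Why: A cationic iridium hydride shifts the double bond of 6 (the kinetically trans-selective allyl ether to propenyl ether isomerisation) to give the (E)-γ-aryloxyallylboronate 7; chiral-phosphoric-acid-catalysed allylboration through a closed chair then holds the γ-aryloxy group equatorial, so the E geometry fixes the anti (erythro) C7/C8 relationship, and the acid directs addition to the Si face of 2, giving 7R and hence 8S.

Step 5
Reactants: 8
Product: 9 TBS ether of 8, {[(1R,2S)-2-(4-bromo-2,6-dimethoxyphenoxy)-1-[3-methoxy-4-(TIPSO)phenyl]but-3-en-1-yl]oxy}(tert-butyl)dimethylsilane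
Conditions: TBSOTf, 2,6-lutidine, CH2Cl2, −40 → 0 °C
Reagents that add atoms: tert-butyldimethylsilyl trifluoromethanesulfonate, CC(C)(C)[Si](C)(C)OS(=O)(=O)C(F)(F)F
Why: Silylation of the hindered secondary benzylic alcohol with the silyl triflate; the ether removes the only acidic proton before the organolithium step and is cleaved with the other silyl groups in step 20.

Step 6
Reactants: 9
Product: 11 4-({(1R,2S)-1-(TBSO)-1-[3-methoxy-4-(TIPSO)phenyl]but-3-en-2-yl}oxy)-3,5-dimethoxybenzaldehyde, via aryllithium 10 (not isolated)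
Conditions: n-BuLi, THF, −78 °C; DMF, −78 → 0 °C; aq. NH4Cl
Reagents that add atoms: N,N-dimethylformamide, CN(C)C=O
Why: Bromine–lithium exchange at −78 °C is faster than any deprotonation, and formylation of aryllithium 10 with DMF (Bouveault aldehyde synthesis) places the carbon that becomes C7′; no stereocentre is touched.

Step 7
Reactants: 12 4-bromo-2-methoxyphenol; 13 allyl bromide (3-bromoprop-1-ene)
Product: 14 4-bromo-2-methoxy-1-(prop-2-en-1-yloxy)benzene
Conditions: K2CO3, acetone, reflux
Reagents that add atoms: none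
Why: Williamson etherification of the phenol; it sets up the sigmatropic shift of step 8.

Step 8
Reactants: 14
Product: 15 2-allyl-4-bromo-6-methoxyphenol
Conditions: N,N-diethylaniline, 190 °C
Reagents that add atoms: none
Why: Aromatic Claisen rearrangement ([3,3] shift, then tautomerisation); one ortho position is blocked by OMe, so the allyl group can only arrive at the carbon that becomes C3a of ring D, leaving Br para to oxygen.

Step 9
Reactants: 15
Product: 16 5-bromo-1-methoxy-2-(methoxymethoxy)-3-(prop-2-en-1-yl)benzene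
Conditions: NaH, MOMCl, THF/DMF, 0 °C → rt
Reagents that add atoms: chloromethyl methyl ether (MOMCl), COCCl
Why: Acetal protection of the hindered phenol through its sodium salt; MOM should be stable to metathesis, the iridium hydride and the phosphoric acid, and it is removed by the same acid that closes the ring in step 13.

Step 10
Reactants: 16; 17 vinylboronic acid pinacol ester (2-ethenyl-4,4,5,5-tetramethyl-1,3,2-dioxaborolane)
Product: 18 2-{(E)-3-[5-bromo-3-methoxy-2-(methoxymethoxy)phenyl]prop-1-en-1-yl}-4,4,5,5-tetramethyl-1,3,2-dioxaborolane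
Conditions: second-generation Grubbs catalyst (3 mol%), CH2Cl2, 40 °C
Reagents that add atoms: none
Why: Olefin cross-metathesis of a terminal allylarene with the vinylboronate should give the (E)-alkenylboronate with loss of ethylene; it adds the boron-bearing carbon without touching the aryl bromide.

Step 11
Reactants: 19 syringaldehyde (4-hydroxy-3,5-dimethoxybenzaldehyde); 4 propargyl bromide
Product: 20 3,5-dimethoxy-4-(prop-2-yn-1-yloxy)benzaldehyde
Conditions: K2CO3, DMF, 50 °C
Reagents that add atoms: none
Why: Williamson etherification; the propargyl group protects the phenol of ring C through steps 12–15 and is also the three-carbon precursor of C8′/C9′, so the hindered ring-C ether oxygen is installed at a primary carbon.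

Step 12
Reactants: 18; 20
Product: 22 (1S,2R)-2-[5-bromo-3-methoxy-2-(methoxymethoxy)phenyl]-1-[3,5-dimethoxy-4-(prop-2-yn-1-yloxy)phenyl]but-3-en-1-ol, via allylboronate 21 (not isolated)
Conditions: [Ir(cod)(PPh2Me)2]PF6 (3 mol%, activated with H2, then Ar), THF, rt; Florisil pad, toluene; 20, (S)-TRIP (10 mol%), 4 Å MS, −20 → 0 °C; aq. NaHCO3
Reagents that add atoms: none
Why: Same transposition (here into conjugation with ring D) and allylboration as in step 4, with an aryl carbon in place of the aryloxy group at the γ-position; Si-face addition through the chair with the γ-aryl group equatorial should give the anti adduct and set C8″ (R at this stage by priority), the only centre of 22 that has to survive. The alkyne of 20 never meets the iridium catalyst.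

Step 13
Reactants: 22
Product: 23 (2R,3R)-5-bromo-2-[3,5-dimethoxy-4-(prop-2-yn-1-yloxy)phenyl]-3-ethenyl-7-methoxy-2,3-dihydro-1-benzofuran
Conditions: conc. HCl (cat.), MeOH/THF, 45 °C
Reagents that add atoms: none
Why: Acid removes the MOM acetal and ionises the p-alkoxybenzylic alcohol; the freed ortho phenol captures the cation to close the five-membered ring (O1–C2), and because this closure is reversible the 2-aryl group settles trans to the 3-vinyl group, so C2 (R) is relayed from C3 by substrate control, as in classical phenylcoumaran cyclodehydrations.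

Step 14
Reactants: 23
Product: 25 [(2R,3S)-5-bromo-2-[3,5-dimethoxy-4-(prop-2-yn-1-yloxy)phenyl]-7-methoxy-2,3-dihydro-1-benzofuran-3-yl]methanol, via aldehyde 24 (not isolated)
Conditions: OsO4 (2 mol%), NaIO4, 2,6-lutidine, dioxane/H2O, rt; extraction; NaBH4, MeOH, 0 °C
Reagents that add atoms: osmium tetroxide (oxygen carrier), O=[Os](=O)(=O)=O; sodium periodate (terminal oxygen source), [Na+].[O-]I(=O)(=O)=O
Why: Lemieux–Johnson cleavage of the only alkene (the alkyne and the arenes react far more slowly) and borohydride reduction give the C9″ hydroxymethyl group; aldehyde 24 can epimerise at C3 only towards the trans isomer already present, because C2 is fixed.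

Step 15
Reactants: 25
Product: 26 TBS ether of 25, (2R,3S)-5-bromo-3-(TBSOCH2)-2-[3,5-dimethoxy-4-(prop-2-yn-1-yloxy)phenyl]-7-methoxy-2,3-dihydro-1-benzofuran
Conditions: TBSCl, imidazole, DMF, rt
Reagents that add atoms: tert-butylchlorodimethylsilane (TBSCl), CC(C)(C)[Si](C)(C)Cl
Why: Standard silylation of the primary alcohol, so that no hydroxyl competes for boron or for the acid catalyst in steps 16 and 17.

Step 16
Reactants: 26
Product: 27 2-[(E)-3-{4-[(2R,3S)-5-bromo-3-(TBSOCH2)-7-methoxy-2,3-dihydro-1-benzofuran-2-yl]-2,6-dimethoxyphenoxy}prop-1-en-1-yl]-4,4,5,5-tetramethyl-1,3,2-dioxaborolane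
Conditions: pinacolborane, Cp2Zr(H)Cl (10 mol%), Et3N (10 mol%), CH2Cl2, 40 °C
Reagents that add atoms: pinacolborane, [H]B1OC(C)(C)C(C)(C)O1
Why: Same syn hydroboration as in step 3, now on the propargyl ether of ring C; aryl bromide, silyl ether and the dihydrobenzofuran are spectators.

Step 17
Reactants: 27; 11
Product: 29 (1R,2S)-2-{4-[(2R,3S)-5-bromo-3-(TBSOCH2)-7-methoxy-2,3-dihydro-1-benzofuran-2-yl]-2,6-dimethoxyphenoxy}-1-[4-({(1R,2S)-1-(TBSO)-1-[3-methoxy-4-(TIPSO)phenyl]but-3-en-2-yl}oxy)-3,5-dimethoxyphenyl]but-3-en-1-ol, via allylboronate 28 (not isolated)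
Conditions: [Ir(cod)(PPh2Me)2]PF6 (3 mol%, activated with H2, then Ar), THF, rt; Florisil pad, toluene; 11, (S)-TRIP (10 mol%), 4 Å MS, −30 → 0 °C; aq. NaHCO3
Reagents that add atoms: none
Why: A cationic iridium hydride moves the double bond of 27 by a 1,3-hydrogen shift to the (E)-γ-aryloxyallylboronate 28, E because this catalyst class converts allyl ethers kinetically into trans-propenyl ethers, and the iridium is removed before 11 is added so that the allyl aryl ether of 11 is not isomerised. 28 then adds to the aldehyde of 11 as a type 1 allylmetal reagent through a six-membered chair with B–O coordination, the aldehyde aryl group and the γ-aryloxy group both equatorial, which translates the E geometry into the anti (erythro) C7′–C8′ relationship. The chiral phosphoric acid hydrogen-bonds to the pseudo-axial boronate oxygen and to the formyl hydrogen and thereby leaves the Si face of the aldehyde open, giving 7′R and, through the chair, 8′S. The closest known reaction type is the chiral-phosphoric-acid-catalysed allylboration of aryl aldehydes with γ-alkoxy- and γ-alkyl-substituted pinacol allylboronates, including its combination with iridium-catalysed transposition of alkenylboronates. No ring is closed; the step forms the C7′–C8′ bond, sets both stereocentres of the B–C unit and joins the two halves. The selectivity needed is catalyst control over the two existing stereocentre pairs, and the substrates secure it because those centres lie six bonds or more from the reacting carbons, beyond rings B and C. Chemoselectivity follows from the aldehyde being the only electrophile for the boronate, with the silyl ethers, the aryl bromide and the vinyl group as spectators. The hindered C8′–O–aryl ether is already in place, made at a primary carbon in step 11.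

Step 18
Reactants: 29
Product: 31 (1R,2S)-2-{4-[(2R,3S)-5-bromo-3-(TBSOCH2)-7-methoxy-2,3-dihydro-1-benzofuran-2-yl]-2,6-dimethoxyphenoxy}-1-[4-({(1R,2S)-1-(TBSO)-3-hydroxy-1-[3-methoxy-4-(TIPSO)phenyl]propan-2-yl}oxy)-3,5-dimethoxyphenyl]propane-1,3-diol, via dialdehyde 30 (not isolated)
Conditions: OsO4 (4 mol%), NaIO4, 2,6-lutidine, dioxane/H2O, rt; extraction; NaBH4, MeOH, −20 → 0 °C
Reagents that add atoms: osmium tetroxide (oxygen carrier), O=[Os](=O)(=O)=O; sodium periodate (terminal oxygen source), [Na+].[O-]I(=O)(=O)=O
Why: Double Lemieux–Johnson cleavage of the two terminal vinyl groups and immediate borohydride reduction of dialdehyde 30 unveil the C9 and C9′ hydroxymethyl groups in one operation; 2,6-lutidine buffering and prompt reduction should keep the α-aryloxy aldehydes from epimerising at C8/C8′ or undergoing retro-aldol cleavage.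

Step 19
Reactants: 31; 32 (E)-2-(3,3-diethoxyprop-1-en-1-yl)-4,4,5,5-tetramethyl-1,3,2-dioxaborolane
Product: 34 (E)-3-[(2R,3S)-3-(TBSOCH2)-2-{4-[((1R,2S)-1,3-dihydroxy-1-{4-[((1R,2S)-1-(TBSO)-3-hydroxy-1-[3-methoxy-4-(TIPSO)phenyl]propan-2-yl)oxy]-3,5-dimethoxyphenyl}propan-2-yl)oxy]-3,5-dimethoxyphenyl}-7-methoxy-2,3-dihydro-1-benzofuran-5-yl]prop-2-enal, via diethyl acetal 33 (not isolated)
Conditions: Pd(dppf)Cl2 (5 mol%), K3PO4, 1,4-dioxane/H2O, 80 °C; then aq. citric acid, THF, rt
Reagents that add atoms: water, O
Why: Suzuki–Miyaura coupling of the unhindered aryl bromide of ring D with the (E)-alkenylboronate proceeds with retention of alkene geometry and tolerates free hydroxyl groups; the conjugated acetal 33 is hydrolysed by weak aqueous acid that spares silyl ethers and benzylic alcohols, so the enal appears only after all oxidative and hydride steps.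

Step 20
Reactants: 34
Product: 35 CNP0192639.1, (E)-3-[(2R,3S)-2-{4-[((1R,2S)-1-{4-[((1R,2S)-1,3-dihydroxy-1-(4-hydroxy-3-methoxyphenyl)propan-2-yl)oxy]-3,5-dimethoxyphenyl}-1,3-dihydroxypropan-2-yl)oxy]-3,5-dimethoxyphenyl}-3-(hydroxymethyl)-7-methoxy-2,3-dihydro-1-benzofuran-5-yl]prop-2-enal
Conditions: TBAF, AcOH, THF, 0 °C → rt
Reagents that add atoms: none
Why: Fluoride cleaves the phenolic TIPS ether and both TBS ethers in one step; acetic acid buffering keeps the medium near neutral, so the enal, the free phenol and the benzylic alcohols (none of them β to a carbonyl) are not endangered.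

## Compound list

1 | vanillin | COc1cc(C=O)ccc1O | starting material
2 | 3-methoxy-4-(TIPSO)benzaldehyde | COc1cc(C=O)ccc1O[Si](C(C)C)(C(C)C)C(C)C | intermediate
3 | 4-bromo-2,6-dimethoxyphenol | COc1cc(Br)cc(OC)c1O | starting material
4 | propargyl bromide | C#CCBr | starting material
5 | 5-bromo-1,3-dimethoxy-2-(prop-2-yn-1-yloxy)benzene | COc1cc(Br)cc(OC)c1OCC#C | intermediate
6 | 2-[(E)-3-(4-bromo-2,6-dimethoxyphenoxy)prop-1-en-1-yl]-Bpin | COc1cc(Br)cc(OC)c1OC/C=C/B1OC(C)(C)C(C)(C)O1 | intermediate
7 | 2-[(E)-3-(4-bromo-2,6-dimethoxyphenoxy)prop-2-en-1-yl]-Bpin | COc1cc(Br)cc(OC)c1O/C=C/CB1OC(C)(C)C(C)(C)O1 | intermediate (not isolated)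
8 | (1R,2S)-2-(4-bromo-2,6-dimethoxyphenoxy)-1-[3-methoxy-4-(TIPSO)phenyl]but-3-en-1-ol | COc1cc([C@@H](O)[C@H](C=C)Oc2c(OC)cc(Br)cc2OC)ccc1O[Si](C(C)C)(C(C)C)C(C)C | intermediate
9 | TBS ether of 8 (1R,2S) | COc1cc([C@@H](O[Si](C)(C)C(C)(C)C)[C@H](C=C)Oc2c(OC)cc(Br)cc2OC)ccc1O[Si](C(C)C)(C(C)C)C(C)C | intermediate
10 | aryllithium from 9 (Li in place of Br, 1R,2S) | COc1cc([C@@H](O[Si](C)(C)C(C)(C)C)[C@H](C=C)Oc2c(OC)cc([Li])cc2OC)ccc1O[Si](C(C)C)(C(C)C)C(C)C | intermediate (not isolated)
11 | 4-({(1R,2S)-1-(TBSO)-1-[3-methoxy-4-(TIPSO)phenyl]but-3-en-2-yl}oxy)-3,5-dimethoxybenzaldehyde | COc1cc([C@@H](O[Si](C)(C)C(C)(C)C)[C@H](C=C)Oc2c(OC)cc(C=O)cc2OC)ccc1O[Si](C(C)C)(C(C)C)C(C)C | intermediate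
12 | 4-bromo-2-methoxyphenol | COc1cc(Br)ccc1O | starting material
13 | allyl bromide | C=CCBr | starting material
14 | 4-bromo-2-methoxy-1-(prop-2-en-1-yloxy)benzene | COc1cc(Br)ccc1OCC=C | intermediate
15 | 2-allyl-4-bromo-6-methoxyphenol | COc1cc(Br)cc(CC=C)c1O | intermediate
16 | 5-bromo-1-methoxy-2-(methoxymethoxy)-3-(prop-2-en-1-yl)benzene | COCOc1c(CC=C)cc(Br)cc1OC | intermediate
17 | vinylboronic acid pinacol ester | C=CB1OC(C)(C)C(C)(C)O1 | starting material
18 | 2-{(E)-3-[5-bromo-3-methoxy-2-(methoxymethoxy)phenyl]prop-1-en-1-yl}-Bpin | COCOc1c(C/C=C/B2OC(C)(C)C(C)(C)O2)cc(Br)cc1OC | intermediate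
19 | syringaldehyde | COc1cc(C=O)cc(OC)c1O | starting material
20 | 3,5-dimethoxy-4-(prop-2-yn-1-yloxy)benzaldehyde | COc1cc(C=O)cc(OC)c1OCC#C | intermediate
21 | 2-{(E)-3-[5-bromo-3-methoxy-2-(methoxymethoxy)phenyl]prop-2-en-1-yl}-Bpin | COCOc1c(/C=C/CB2OC(C)(C)C(C)(C)O2)cc(Br)cc1OC | intermediate (not isolated)
22 | (1S,2R)-2-[5-bromo-3-methoxy-2-(methoxymethoxy)phenyl]-1-[3,5-dimethoxy-4-(prop-2-yn-1-yloxy)phenyl]but-3-en-1-ol | C#CCOc1c(OC)cc(cc1OC)[C@@H](O)[C@H](C=C)c1cc(Br)cc(OC)c1OCOC | intermediate
23 | (2R,3R)-5-bromo-2-[3,5-dimethoxy-4-(prop-2-yn-1-yloxy)phenyl]-3-ethenyl-7-methoxy-2,3-dihydro-1-benzofuran | C#CCOc1c(OC)cc(cc1OC)[C@@H]1Oc2c(OC)cc(Br)cc2[C@H]1C=C | intermediate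
24 | (2R,3R)-5-bromo-2-[3,5-dimethoxy-4-(prop-2-yn-1-yloxy)phenyl]-7-methoxy-2,3-dihydro-1-benzofuran-3-carbaldehyde | C#CCOc1c(OC)cc(cc1OC)[C@@H]1Oc2c(OC)cc(Br)cc2[C@H]1C=O | intermediate (not isolated)
25 | [(2R,3S)-5-bromo-2-[3,5-dimethoxy-4-(prop-2-yn-1-yloxy)phenyl]-7-methoxy-2,3-dihydro-1-benzofuran-3-yl]methanol | C#CCOc1c(OC)cc(cc1OC)[C@@H]1Oc2c(OC)cc(Br)cc2[C@H]1CO | intermediate
26 | TBS ether of 25 (2R,3S) | C#CCOc1c(OC)cc(cc1OC)[C@@H]1Oc2c(OC)cc(Br)cc2[C@H]1CO[Si](C)(C)C(C)(C)C | intermediate
27 | 2-[(E)-3-{4-[(2R,3S)-5-bromo-3-(TBSOCH2)-7-methoxy-2,3-dihydro-1-benzofuran-2-yl]-2,6-dimethoxyphenoxy}prop-1-en-1-yl]-Bpin | COc1cc([C@@H]2Oc3c(OC)cc(Br)cc3[C@H]2CO[Si](C)(C)C(C)(C)C)cc(OC)c1OC/C=C/B1OC(C)(C)C(C)(C)O1 | intermediate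
28 | 2-[(E)-3-{4-[(2R,3S)-5-bromo-3-(TBSOCH2)-7-methoxy-2,3-dihydro-1-benzofuran-2-yl]-2,6-dimethoxyphenoxy}prop-2-en-1-yl]-Bpin | COc1cc([C@@H]2Oc3c(OC)cc(Br)cc3[C@H]2CO[Si](C)(C)C(C)(C)C)cc(OC)c1O/C=C/CB1OC(C)(C)C(C)(C)O1 | intermediate (not isolated)
29 | union product, (7R,8S,7′R,8′S,2″R,3″S), C8 and C8′ bearing vinyl groups (full name in step 17) | COc1cc([C@@H](O[Si](C)(C)C(C)(C)C)[C@H](C=C)Oc2c(OC)cc([C@@H](O)[C@H](C=C)Oc3c(OC)cc([C@@H]4Oc5c(OC)cc(Br)cc5[C@H]4CO[Si](C)(C)C(C)(C)C)cc3OC)cc2OC)ccc1O[Si](C(C)C)(C(C)C)C(C)C | intermediate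
30 | dialdehyde, 29 with CHO in place of each CH=CH2 (same spatial arrangement; C8 and C8′ become R by priority: 7R,8R,7′R,8′R,2″R,3″S) | COc1cc([C@@H](O[Si](C)(C)C(C)(C)C)[C@H](C=O)Oc2c(OC)cc([C@@H](O)[C@H](C=O)Oc3c(OC)cc([C@@H]4Oc5c(OC)cc(Br)cc5[C@H]4CO[Si](C)(C)C(C)(C)C)cc3OC)cc2OC)ccc1O[Si](C(C)C)(C(C)C)C(C)C | intermediate (not isolated)
31 | triol, (7R,8S,7′R,8′S,2″R,3″S), free C9–OH, C7′–OH, C9′–OH (full name in step 18) | COc1cc([C@@H](O[Si](C)(C)C(C)(C)C)[C@H](CO)Oc2c(OC)cc([C@@H](O)[C@H](CO)Oc3c(OC)cc([C@@H]4Oc5c(OC)cc(Br)cc5[C@H]4CO[Si](C)(C)C(C)(C)C)cc3OC)cc2OC)ccc1O[Si](C(C)C)(C(C)C)C(C)C | intermediate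
32 | (E)-2-(3,3-diethoxyprop-1-en-1-yl)-4,4,5,5-tetramethyl-1,3,2-dioxaborolane | CCOC(OCC)/C=C/B1OC(C)(C)C(C)(C)O1 | starting material
33 | diethyl acetal of 34, 31 with (E)-3,3-diethoxyprop-1-enyl in place of Br | COc1cc([C@@H](O[Si](C)(C)C(C)(C)C)[C@H](CO)Oc2c(OC)cc([C@@H](O)[C@H](CO)Oc3c(OC)cc([C@@H]4Oc5c(OC)cc(/C=C/C(OCC)OCC)cc5[C@H]4CO[Si](C)(C)C(C)(C)C)cc3OC)cc2OC)ccc1O[Si](C(C)C)(C(C)C)C(C)C | intermediate (not isolated)
34 | tris-silylated target, (E)-enal (full name in step 19) | COc1cc([C@@H](O[Si](C)(C)C(C)(C)C)[C@H](CO)Oc2c(OC)cc([C@@H](O)[C@H](CO)Oc3c(OC)cc([C@@H]4Oc5c(OC)cc(/C=C/C=O)cc5[C@H]4CO[Si](C)(C)C(C)(C)C)cc3OC)cc2OC)ccc1O[Si](C(C)C)(C(C)C)C(C)C | intermediate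
35 | CNP0192639.1 (full name in step 20) | COc1cc([C@@H](O)[C@H](CO)Oc2c(OC)cc([C@@H](O)[C@H](CO)Oc3c(OC)cc([C@@H]4Oc5c(OC)cc(/C=C/C=O)cc5[C@H]4CO)cc3OC)cc2OC)ccc1O | target

## Step count and risk

Total: 20 steps. Longest linear sequence: 13 steps from 12 (steps 7–10, 12–20). The branch to 11 has 6 steps (1–6).

Step 17 (key). Most likely to go wrong:
- loss of E geometry of 28 during or after the transposition, which would lead to the threo diad;
- incomplete facial control by the catalyst with so bulky a γ-aryloxy group and so large an aldehyde, letting the uncatalysed pathway compete and giving the (7′S,8′R) diad;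
- carry-over of iridium hydride, which would isomerise the allyl aryl ether of 11 or 29.

Fallback (stereocontrol moved from an external catalyst to a chiral diol on boron): it sets out from 27. Oxidative removal of pinacol (NaIO4, NH4OAc, acetone/H2O) would give the boronic acid F1. Esterification with diisopropyl (R,R)-tartrate (MgSO4, toluene) would give the tartrate alkenylboronate F2. The same iridium transposition would give the (E)-allylboronate F3, used without isolation and added to 11 in toluene at −78 °C with 4 Å MS. Tartrate allylboronates of this γ-oxy type are known to pass the E geometry on to the anti adduct, and the (R,R)-ester is the one expected to attack the Si face. The sequence comes back to the route at 29; a minor diad isomer would be removed by chromatography there or at 31.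

Step 4. The same two failure modes (E/Z erosion in the transposition, insufficient facial control) arise on the small partners. Steps 12 and 17 rest on the same catalyst pair, so this step is the inexpensive test of the method. Fallback (resolution in place of asymmetric catalysis): it sets out from 6 and 2. The uncatalysed addition of 7 to 2 (toluene, rt) should still give only the anti adduct, because that follows from the chair and the E geometry alone, now as the racemate: 8 together with its enantiomer F4. Preparative chromatography on a chiral stationary phase separates the two and returns 8 to the route.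

Step 13. Most likely to go wrong: cation-derived side reactions. The benzylic cation at C7″ has a vinyl-bearing neighbour, so a 1,2-shift of ring D (to an allyl cation) or proton loss to a conjugated diene can compete with ring closure. Ionisation may also be slow because the 4-alkoxy group of ring C is twisted by its two ortho OMe groups. Fallback (remove the vinyl group before the cation is made): it sets out from 22. Ozonolysis at −78 °C (CH2Cl2/MeOH, Sudan Red 7B as end-point indicator) with NaBH4 added cold would give, through the aldehyde F5, the 1,3-diol F6. Acid cyclodehydration of F6 (HCl, MeOH) is the classical phenylcoumaran closure and gives 25 directly, where the route is rejoined. The price is that the open-chain α-aryl aldehyde F5 must be reduced cold before it can epimerise at C8″.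

Step 18. Most likely to go wrong: base-induced epimerisation at C8 or C8′ through the enols of the α-aryloxy aldehydes in 30, retro-aldol cleavage of the β-hydroxy aldehyde of the B–C unit, or β-elimination of the C7 silyloxy group during the periodate stage. Fallback (block the free C7′–OH and avoid a basic aldehyde stage): it sets out from 29. TESOTf/2,6-lutidine would give the triethylsilyl ether F7. Ozonolysis (CH2Cl2/MeOH, −78 °C) with NaBH4 added cold would give, through the dialdehyde F8, the diol F9. PPTS in MeOH removes only the triethylsilyl group and returns 31.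

## Further compounds

F1 | step 17 | (E)-[3-{4-[(2R,3S)-5-bromo-3-(TBSOCH2)-7-methoxy-2,3-dihydro-1-benzofuran-2-yl]-2,6-dimethoxyphenoxy}prop-1-en-1-yl]boronic acid | COc1cc([C@@H]2Oc3c(OC)cc(Br)cc3[C@H]2CO[Si](C)(C)C(C)(C)C)cc(OC)c1OC/C=C/B(O)O
F2 | step 17 | diisopropyl (4R,5R)-2-[(E)-3-(aryloxy)prop-1-en-1-yl]-1,3,2-dioxaborolane-4,5-dicarboxylate, aryl as in F1 | COc1cc([C@@H]2Oc3c(OC)cc(Br)cc3[C@H]2CO[Si](C)(C)C(C)(C)C)cc(OC)c1OC/C=C/B1O[C@@H](C(=O)OC(C)C)[C@H](C(=O)OC(C)C)O1
F3 | step 17 | diisopropyl (4R,5R)-2-[(E)-3-(aryloxy)prop-2-en-1-yl]-1,3,2-dioxaborolane-4,5-dicarboxylate, aryl as in F1 | COc1cc([C@@H]2Oc3c(OC)cc(Br)cc3[C@H]2CO[Si](C)(C)C(C)(C)C)cc(OC)c1O/C=C/CB1O[C@@H](C(=O)OC(C)C)[C@H](C(=O)OC(C)C)O1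
F4 | step 4 | (1S,2R)-2-(4-bromo-2,6-dimethoxyphenoxy)-1-[3-methoxy-4-(TIPSO)phenyl]but-3-en-1-ol (enantiomer of 8) | COc1cc([C@H](O)[C@@H](C=C)Oc2c(OC)cc(Br)cc2OC)ccc1O[Si](C(C)C)(C(C)C)C(C)C
F5 | step 13 | (2R,3S)-2-[5-bromo-3-methoxy-2-(methoxymethoxy)phenyl]-3-[3,5-dimethoxy-4-(prop-2-yn-1-yloxy)phenyl]-3-hydroxypropanal | C#CCOc1c(OC)cc(cc1OC)[C@@H](O)[C@H](C=O)c1cc(Br)cc(OC)c1OCOC
F6 | step 13 | (1S,2S)-2-[5-bromo-3-methoxy-2-(methoxymethoxy)phenyl]-1-[3,5-dimethoxy-4-(prop-2-yn-1-yloxy)phenyl]propane-1,3-diol | C#CCOc1c(OC)cc(cc1OC)[C@@H](O)[C@H](CO)c1cc(Br)cc(OC)c1OCOC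
F7 | step 18 | C7′ triethylsilyl ether of 29 | COc1cc([C@@H](O[Si](C)(C)C(C)(C)C)[C@H](C=C)Oc2c(OC)cc([C@@H](O[Si](CC)(CC)CC)[C@H](C=C)Oc3c(OC)cc([C@@H]4Oc5c(OC)cc(Br)cc5[C@H]4CO[Si](C)(C)C(C)(C)C)cc3OC)cc2OC)ccc1O[Si](C(C)C)(C(C)C)C(C)C
F8 | step 18 | dialdehyde from F7 (CHO in place of each CH=CH2) | COc1cc([C@@H](O[Si](C)(C)C(C)(C)C)[C@H](C=O)Oc2c(OC)cc([C@@H](O[Si](CC)(CC)CC)[C@H](C=O)Oc3c(OC)cc([C@@H]4Oc5c(OC)cc(Br)cc5[C@H]4CO[Si](C)(C)C(C)(C)C)cc3OC)cc2OC)ccc1O[Si](C(C)C)(C(C)C)C(C)C
F9 | step 18 | C7′ triethylsilyl ether of 31 | COc1cc([C@@H](O[Si](C)(C)C(C)(C)C)[C@H](CO)Oc2c(OC)cc([C@@H](O[Si](CC)(CC)CC)[C@H](CO)Oc3c(OC)cc([C@@H]4Oc5c(OC)cc(Br)cc5[C@H]4CO[Si](C)(C)C(C)(C)C)cc3OC)cc2OC)ccc1O[Si](C(C)C)(C(C)C)C(C)C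
A1 | alternative 1 | ethyl 2-{4-[(2R,3S)-5-bromo-3-(TBSOCH2)-7-methoxy-2,3-dihydro-1-benzofuran-2-yl]-2,6-dimethoxyphenoxy}acetate | CCOC(=O)COc1c(OC)cc(cc1OC)[C@@H]1Oc2c(OC)cc(Br)cc2[C@H]1CO[Si](C)(C)C(C)(C)C
A2 | alternative 1 | 4-benzyl-3-(2-{4-[(2R,3S)-5-bromo-3-(TBSOCH2)-7-methoxy-2,3-dihydro-1-benzofuran-2-yl]-2,6-dimethoxyphenoxy}acetyl)oxazolidin-2-one (the auxiliary, a single enantiomer, is written and drawn without its stereodescriptor) | O=C(COc1c(OC)cc(cc1OC)[C@@H]1Oc2c(OC)cc(Br)cc2[C@H]1CO[Si](C)(C)C(C)(C)C)N1C(=O)OCC1Cc1ccccc1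
A3 | alternative 2 | bis(α-aryloxy-β-keto ester): ring A–CO–CH(CO2Et)–O–ring B–CO–CH(CO2Et)–O–ring C of the (2R,3S)-phenylcoumaran, C8 and C8′ stereolabile | CCOC(=O)C(Oc1c(OC)cc(cc1OC)C(=O)C(Oc1c(OC)cc(cc1OC)[C@@H]1Oc2c(OC)cc(Br)cc2[C@H]1CO[Si](C)(C)C(C)(C)C)C(=O)OCC)C(=O)c1ccc(O[Si](C(C)C)(C(C)C)C(C)C)c(OC)c1
A4 | alternative 3 | (S)-2-{4-[(2R,3S)-5-bromo-3-(TBSOCH2)-7-methoxy-2,3-dihydro-1-benzofuran-2-yl]-2,6-dimethoxyphenoxy}-3-(TBSO)propanal | O=C[C@H](CO[Si](C)(C)C(C)(C)C)Oc1c(OC)cc(cc1OC)[C@@H]1Oc2c(OC)cc(Br)cc2[C@H]1CO[Si](C)(C)C(C)(C)C
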